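The numbers of this flask are made up; no experiment stands behind them.

An easy step ends this chain: target leaks away first-order to over-reaction product, so you want to know how long it sits exposed to that leak.

- south-east: substrate 2.0 mM; a single well-mixed tank run continuously and read at steady state, 40 s in it on average
- west: substrate 2.0 mM; time 40 s; a closed flask charged with all of it at once and left for 40 s

    intermediate A → intermediate B (k1 = 0.055 s⁻¹)
    target → over-reaction product (k2 = 0.064 s⁻¹)
    substrate + target ⇌ idle adduct, settled at all times (K3 = 210 L mol⁻¹)
    intermediate C → target (k4 = 0.025 s⁻¹)
    2 substrate → homo dimer (k5 = 29 L mol⁻¹ s⁻¹)
    substrate → intermediate A (k6 = 0.024 s⁻¹)
    intermediate B → intermediate C (k7 = 0.080 s⁻¹)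

- percent here means substrate units held: one idle adduct or homo dimer counts as two
- what is said of target includes idle adduct
- two of one species on the left: rate k times its square, two consumed each time
- the stated concentrations are those of everything mixed, before any reaction; amounts are the same in each set-up
- in an amount of target, one idle adduct counts as one target
- run time (west): 40 s

- the set-up with the highest share of target in all that became target or over-reaction product, at the outlet or at the end ("none" if the first two lie within 2 percentage points) (south-east / west / none)
- share of target in all that became target or over-reaction product, at the outlet or at the end, south-east
- share of target in all that became target or over-reaction product, at the outlet or at the end, west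

Target held as idle adduct does not leak in this scheme, so the constant 0.064 s⁻¹ acts on the free fraction f, which is one over one plus 210 L mol⁻¹ times c(substrate). Now take a Damköhler number of your own, the burn number N: that constant times f times the average age of the target present. In the south-east tank, balancing target between leak and outlet gives a share of one over one plus N, so N equal to one is the crossing where leak and outlet take equal parts.

There are two ways to get N. Using the charge of 2.0 mM gives f = 0.704, N = 1.80 and a share of 35.7%. Each turn of dimerisation takes two substrate, which over the 40 s stay makes a group of 2320 L mol⁻¹; solving the tank's substrate balance, feed against washout, the step to intermediate A and dimerisation, gives c(substrate) = 0.598 mM, so f = 0.888 and N = 2.27. The first way cheats, because the tank's contents stand at the outlet level, lower than the charge. So you carry the second burn number, which lies above the crossing, and commit to 30.5%.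

In the west flask, the 4 mean step times add to 112 s, longer than the 40 s run. Births of target are therefore still rising at the end of the run, and as a rough estimate I take the average age as 10.0 s, a quarter of the run. Substrate falls to 0.192 mM, so f = 0.961 and N = 0.615, below the crossing. These ages are bunched, not spread exponentially, so the share is e to the minus N, 54.1%, and my choice is west.

The forecast says west, with 30.5% south-east and 57% west, higher than my flask figure, on the ground that “most target has had little time to over-react”.

The simulation gives west, with 30.5% south-east and 57.1% west. Free target's half-life by its leak alone, 11 s, is shorter than the 40 s, and the burn number is 2.27 in the south-east tank against 0.615 in the west flask. Run on to 45.6 s, the west flask has an estimated burn number of 0.701 by the same quarter age and the same f, and its share stands 5 points from its present value.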